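**Retrosynthetic overview**
- Target ⇐ benzoate opening, at the CH2 group, of a spiro-oxirane that sits next to a cis carbinol; this one opening gives both the CH2OBz group and the tertiary OH.
- That carbinol ⇐ hydride reduction of a ketone (the former phenol carbon), with hydride entering opposite the two flanking C–O bonds.
- cis-3,6-Dibenzoate ⇐ 3,6-endoperoxide by O–O reduction and benzoylation; the second benzoylation is done by a lipase and separates the enantiomers.
- Endoperoxide ⇐ singlet-oxygen [4+2] addition to a spiro-epoxy cyclohexa-2,4-dienone on its oxirane-oxygen face ⇐ periodate dearomatisation of salicyl alcohol.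
- Ring order: the carbocycle is the benzene ring of salicyl alcohol, dearomatised and never built. The oxirane forms first, then the endoperoxide (1,2-dioxane) ring. The peroxide ring is cleaved at once and the oxirane is opened last.

Assumption: racemic intermediates (2 to 5) are named and drawn as the enantiomer that is carried on. Locants are those of 1-oxaspiro[2.5]octane (C2 = CH2, C3 = spiro carbon, C4 = former phenol carbon). C2, C3, C4, C5 and C8 become CH2, C1, C2, C3 and C6 of the target.

**Step 1**
Reactants: 1 salicyl alcohol (2-(hydroxymethyl)phenol)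
Product: 4 rac-(3R,5S,8R)-5,8-dihydroxy-1-oxaspiro[2.5]oct-6-en-4-one, via spiroepoxydienone 2 (not isolated), via endoperoxide 3 (not isolated)
Conditions: NaIO4, H2O, 0 °C, 5 min, extract into cold CH2Cl2 (0.02 M); O2, tetraphenylporphyrin (1 mol %), 590 nm LED, −40 °C; then thiourea, MeOH, −40 to 0 °C
Reagents that add atoms: dioxygen, O=O
Why: Proposed new method: Adler–Becker periodate oxidation gives the racemic spiro-epoxy dienone 2 (known; it dimerises when concentrated), and this diene, which has no allylic hydrogen and so no ene pathway, should add singlet oxygen in a [4+2] cycloaddition across C5 and C8 on the face of the small oxirane oxygen (the face dienophiles take with such dienones), so that thiourea reduction of the O–O bond leaves both new carbinols cis to the oxirane oxygen; the closest known reactions are the Diels–Alder trapping of Adler–Becker dienones and the singlet-oxygen cycloaddition to benzene oxide and cyclohexa-1,3-dienes.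

**Step 2**
Reactants: 4 rac-(3R,5S,8R)-5,8-dihydroxy-1-oxaspiro[2.5]oct-6-en-4-one
Product: 5 rac-(3R,5S,8R)-8-hydroxy-4-oxo-1-oxaspiro[2.5]oct-6-en-5-yl benzoate
Conditions: PhCOCl (1.05 equiv), 2,4,6-collidine, CH2Cl2, −40 °C
Reagents that add atoms: benzoyl chloride, O=C(Cl)c1ccccc1
Why: Base-mediated O-acylation is faster at the α-ketol hydroxyl on C5, which lies between two sp2 carbons, than at the C8 hydroxyl next to the quaternary spiro carbon; no stereocentre is touched.

**Step 3**
Reactants: 5 rac-(3R,5S,8R)-8-hydroxy-4-oxo-1-oxaspiro[2.5]oct-6-en-5-yl benzoate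
Product: 6 (3R,5S,8R)-4-oxo-1-oxaspiro[2.5]oct-6-ene-5,8-diyl dibenzoate
Conditions: Burkholderia cepacia lipase (immobilised), vinyl benzoate (3 equiv), MTBE, 4 Å sieves, 40 °C, to about 50% conversion; silica separation from the unreacted (3S,5R,8S) enantiomer of 5
Reagents that add atoms: vinyl benzoate, C=COC(=O)c1ccccc1
Why: Lipase-catalysed kinetic resolution by irreversible transesterification: by Kazlauskas' rule the enantiomer whose carbinol carries the large quaternary spiro carbon and the medium vinyl CH in the (8R) arrangement is acylated, so the dibenzoate is formed from one enantiomer only and no bond at a stereocentre is made or broken.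

**Step 4**
Reactants: 6 (3R,5S,8R)-4-oxo-1-oxaspiro[2.5]oct-6-ene-5,8-diyl dibenzoate
Product: 7 (3S,4S,5S,8R)-4-hydroxy-1-oxaspiro[2.5]oct-6-ene-5,8-diyl dibenzoate
Conditions: NaBH4, CeCl3·7H2O, MeOH/THF, −78 °C; AcOH quench at −78 °C
Reagents that add atoms: none
Why: Luche 1,2-reduction in which hydride adds to the carbonyl face opposite the two flanking C–O bonds (the C5 benzoate and the oxirane oxygen; polar Felkin–Anh control), which sets the new carbinol as (4S), cis to all three ring oxygens; the cold acidic quench prevents benzoate migration.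

**Step 5**
Reactants: 7 (3S,4S,5S,8R)-4-hydroxy-1-oxaspiro[2.5]oct-6-ene-5,8-diyl dibenzoate
Product: 8 [(1S,2S,3S,6R)-3,6-bis(benzoyloxy)-1,2-dihydroxycyclohex-4-en-1-yl]methyl benzoate
Conditions: Ti(OiPr)4 (1.5 equiv), PhCO2H (1.5 equiv), CH2Cl2, 0 °C to rt; aqueous tartaric acid work-up
Reagents that add atoms: benzoic acid, OC(=O)c1ccccc1
Why: Sharpless titanium-mediated opening of a 2,3-epoxy alcohol: the titanium alkoxide of the cis hydroxyl holds the oxirane oxygen and benzoate attacks the unsubstituted CH2 in an SN2 step, so the C–O bond at the quaternary carbon is not broken and its configuration is kept.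

**Compound list**
1 | salicyl alcohol, 2-(hydroxymethyl)phenol | OCc1ccccc1O | starting material
2 | rac-(3S)-1-oxaspiro[2.5]octa-5,7-dien-4-one (racemate; enantiomer carried on is shown) | O=C1C=CC=C[C@]12CO2 | intermediate
3 | rac-(1S,4R,5R)-spiro[2,3-dioxabicyclo[2.2.2]oct-7-ene-5,2'-oxiran]-6-one; peroxide bridge syn to the oxirane oxygen (racemate) | O=C1[C@H]2OO[C@H](C=C2)[C@]13CO3 | intermediate
4 | rac-(3R,5S,8R)-5,8-dihydroxy-1-oxaspiro[2.5]oct-6-en-4-one; both hydroxyls cis to the oxirane oxygen (racemate) | O=C1[C@@H](O)C=C[C@@H](O)[C@]12CO2 | intermediate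
5 | rac-(3R,5S,8R)-8-hydroxy-4-oxo-1-oxaspiro[2.5]oct-6-en-5-yl benzoate (racemate) | O=C1[C@@H](OC(=O)c2ccccc2)C=C[C@@H](O)[C@]13CO3 | intermediate
6 | (3R,5S,8R)-4-oxo-1-oxaspiro[2.5]oct-6-ene-5,8-diyl dibenzoate | O=C1[C@@H](OC(=O)c2ccccc2)C=C[C@@H](OC(=O)c2ccccc2)[C@]13CO3 | intermediate
7 | (3S,4S,5S,8R)-4-hydroxy-1-oxaspiro[2.5]oct-6-ene-5,8-diyl dibenzoate; hydroxyl, both benzoates and oxirane oxygen all on one face | O[C@H]1[C@@H](OC(=O)c2ccccc2)C=C[C@@H](OC(=O)c2ccccc2)[C@]13CO3 | intermediate
8 | [(1S,2S,3S,6R)-3,6-bis(benzoyloxy)-1,2-dihydroxycyclohex-4-en-1-yl]methyl benzoate | O=C(OC[C@@]1(O)[C@H](OC(=O)c2ccccc2)C=C[C@H](OC(=O)c2ccccc2)[C@@H]1O)c1ccccc1 | target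

**Totals and risks**
Total step count: 5. Longest linear sequence: 5.

The three steps most likely to fail are steps 1, 3 and 4.

Step 1 may fail because dienone 2 is electron-poor and may dimerise faster than it takes up singlet oxygen. The fallback sets out from 2 (cold CH2Cl2 solution as in step 1) and returns at 4. NaBH4 and CeCl3·7H2O in MeOH at −78 °C reduce 2 to the dienol rac-(3S,4R)-1-oxaspiro[2.5]octa-5,7-dien-4-ol F1; its carbinol centre is later erased. F1 is an electron-rich diene that cannot dimerise as a dienone, though it is acid-labile and must be kept cold and base-washed. O2, tetraphenylporphyrin and 590 nm light in CH2Cl2 at −78 °C add singlet oxygen on the oxirane-oxygen face to give the endoperoxide alcohol rac-(1S,4R,5S,6R)-spiro[2,3-dioxabicyclo[2.2.2]oct-7-ene-5,2'-oxiran]-6-ol F2. Dess–Martin periodinane with NaHCO3 then gives the keto endoperoxide 3, and thiourea as in step 1 gives 4.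

Step 3 may fail because vinyl benzoate is a slow acyl donor and the carbinol is hindered, so rate or selectivity may be too low. The fallback sets out from racemic 5 and returns at 6. PhCOCl, pyridine and DMAP at 0 °C give the racemic dibenzoate, that is 6 together with its mirror image (3S,5R,8S)-4-oxo-1-oxaspiro[2.5]oct-6-ene-5,8-diyl dibenzoate F3. Preparative SFC on an amylose tris(3,5-dimethylphenylcarbamate) phase separates the two, and 6 goes on to step 4.

Step 4 may fail if hydride enters from the oxirane-oxygen face and gives the C4 epimer. The fallback sets out from 6 and returns at 8. The oxirane is first hydrated at its CH2 (catalytic HClO4, THF/H2O, 0 °C; the carbon alpha to the ketone does not ionise) to the diol ketone (1S,4R,5R)-5-hydroxy-5-(hydroxymethyl)-6-oxocyclohex-2-ene-1,4-diyl dibenzoate F4. Me4NBH(OAc)3 in MeCN/AcOH at −30 °C then delivers hydride intramolecularly from the primary alkoxyborohydride, which lies on the face opposite the tertiary hydroxyl (Evans–Saksena reduction). This gives the triol (1S,4R,5S,6S)-5,6-dihydroxy-5-(hydroxymethyl)cyclohex-2-ene-1,4-diyl dibenzoate F5. PhCOCl and collidine at −30 °C acylate only the primary hydroxyl and give 8.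

**Further compounds**
F1 | step 1 | rac-(3S,4R)-1-oxaspiro[2.5]octa-5,7-dien-4-ol | O[C@@H]1C=CC=C[C@]12CO2
F2 | step 1 | rac-(1S,4R,5S,6R)-spiro[2,3-dioxabicyclo[2.2.2]oct-7-ene-5,2'-oxiran]-6-ol | O[C@@H]1[C@H]2OO[C@H](C=C2)[C@]13CO3
F3 | step 3 | (3S,5R,8S)-4-oxo-1-oxaspiro[2.5]oct-6-ene-5,8-diyl dibenzoate | O=C1[C@H](OC(=O)c2ccccc2)C=C[C@H](OC(=O)c2ccccc2)[C@@]13CO3
F4 | step 4 | (1S,4R,5R)-5-hydroxy-5-(hydroxymethyl)-6-oxocyclohex-2-ene-1,4-diyl dibenzoate | O=C1[C@@H](OC(=O)c2ccccc2)C=C[C@@H](OC(=O)c2ccccc2)[C@]1(O)CO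
F5 | step 4 | (1S,4R,5S,6S)-5,6-dihydroxy-5-(hydroxymethyl)cyclohex-2-ene-1,4-diyl dibenzoate | O[C@H]1[C@@H](OC(=O)c2ccccc2)C=C[C@@H](OC(=O)c2ccccc2)[C@]1(O)CO
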